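**Retrosynthetic overview**
- Kushenol B ⇐ its tetra-MOM ether; ring C is closed last by an enantioselective oxa-Michael addition of the only free phenol of a 2′-hydroxychalcone (sets 2S).
- Chalcone ⇐ fully substituted ring A aryllithium + ring B cinnamoyl Weinreb amide (from resorcinol by iodination and Heck reaction).
- (R)-Lavandulyl chain ⇐ grown on ring A by three 1,2-boronate shifts: ArLi → ArCH2Bpin; then the key stereospecific 1,2-shift of the benzyl group from boron onto a sparteine-lithiated homoprenyl benzoate (sets R); then Zweifel isopropenylation.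
- Ring A ⇐ resorcinol: bis-MOM ether, ortho-lithiation/prenylation, Ir C–H borylation/oxidation for the third oxygen, THP ether to mark the future O1.
- Ring order: rings A and B come from resorcinol; ring C is the only ring formed, in the second-to-last step.

Assumption: the SMILES encodes 2S at C2 and R at the lavandulyl carbon; the THP acetal carbon in 8–11, 15, 16, 19–21 and 25–27 is an unspecified 1:1 mixture that disappears in step 11.

**Step 1**
Reactants: 1 resorcinol
Product: 2 1,3-bis(methoxymethoxy)benzene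
Conditions: MOMCl (2.4 equiv), iPr2NEt, CH2Cl2, 0 °C → rt
Reagents that add atoms: chloromethyl methyl ether, COCCl
Why: O-alkylation of both phenols (MOM protection) gives base-stable acetal ethers that later act as ortho-directing groups.

**Step 2**
Reactants: 2 1,3-bis(methoxymethoxy)benzene; 3 prenyl bromide (1-bromo-3-methylbut-2-ene)
Product: 5 1,3-bis(methoxymethoxy)-2-(3-methylbut-2-en-1-yl)benzene, via aryllithium 4 (not isolated)
Conditions: nBuLi, THF, 0 °C → rt; CuI (10 mol %), 3, −78 °C → rt
Reagents that add atoms: none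
Why: Directed ortho-metalation occurs only at the C–H flanked by both OMOM groups, and copper-assisted allylic substitution of the bromide gives the linear prenyl arene.

**Step 3**
Reactants: 5 1,3-bis(methoxymethoxy)-2-(3-methylbut-2-en-1-yl)benzene
Product: 7 3,5-bis(methoxymethoxy)-4-(3-methylbut-2-en-1-yl)phenol, via arylboronate 6 (not isolated)
Conditions: [Ir(OMe)(cod)]2 (1.5 mol %), dtbpy (3 mol %), B2pin2 (1.0 equiv), THF, 60 °C; then 30 % H2O2, 2 M NaOH, 0 °C
Reagents that add atoms: bis(pinacolato)diboron, CC1(C)OB(B2OC(C)(C)C(C)(C)O2)OC1(C)C (boron of intermediate 6 only); hydrogen peroxide, OO (phenol oxygen of 7)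
Why: Sterically controlled iridium-catalysed aromatic C–H borylation attacks the only ring C–H with no ortho substituent (C5), the trisubstituted alkene is a poor partner for the Ir–boryl species, and C–B oxidation gives the phenol at that position.

**Step 4**
Reactants: 7 3,5-bis(methoxymethoxy)-4-(3-methylbut-2-en-1-yl)phenol
Product: 8 2-[3,5-bis(methoxymethoxy)-4-(3-methylbut-2-en-1-yl)phenoxy]oxane (THP ether)
Conditions: 3,4-dihydro-2H-pyran, PPTS (10 mol %), CH2Cl2, rt
Reagents that add atoms: 3,4-dihydro-2H-pyran, C1=COCCC1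
Why: Acid-catalysed addition of the phenol to the enol ether (THP acetal formation) marks the future O1 with a lithiation-compatible group that is far more acid-labile than the aryl MOM ethers.

**Step 5**
Reactants: 8 2-[3,5-bis(methoxymethoxy)-4-(3-methylbut-2-en-1-yl)phenoxy]oxane
Product: 11 2-{[2,4-bis(methoxymethoxy)-3-(3-methylbut-2-en-1-yl)-6-(oxan-2-yloxy)phenyl]methyl}-4,4,5,5-tetramethyl-1,3,2-dioxaborolane, via aryllithium 9 (not isolated), via bromomethyl ate complex 10 (not isolated)
Conditions: nBuLi, TMEDA, THF, −20 → 0 °C; BrCH2Bpin, −78 °C → rt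
Reagents that add atoms: 2-(bromomethyl)-4,4,5,5-tetramethyl-1,3,2-dioxaborolane, BrCB1OC(C)(C)C(C)(C)O1
Why: Directed ortho-metalation between OTHP and OMOM (two equivalent sites) is followed by boronate formation and a Matteson-type 1,2-shift of the aryl group from boron to carbon with loss of bromide.

**Step 6**
Reactants: 12 4-methylpent-3-en-1-ol
Product: 13 4-methylpent-3-en-1-yl 2,4,6-triisopropylbenzoate
Conditions: 2,4,6-triisopropylbenzoic acid, PPh3, DIAD, THF, 0 °C → rt
Reagents that add atoms: 2,4,6-triisopropylbenzoic acid, CC(C)c1cc(C(C)C)c(C(=O)O)c(C(C)C)c1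
Why: Mitsunobu esterification of the primary alcohol gives a hindered benzoate that resists attack by sBuLi and serves as directing and leaving group in the next step.

**Step 7 (key step)**
Reactants: 13 4-methylpent-3-en-1-yl 2,4,6-triisopropylbenzoate; 11 benzylic pinacol boronate
Product: 16 2-{(2R)-1-[2,4-bis(methoxymethoxy)-3-(3-methylbut-2-en-1-yl)-6-(oxan-2-yloxy)phenyl]-5-methylhex-4-en-2-yl}-4,4,5,5-tetramethyl-1,3,2-dioxaborolane, via lithiated ester 14 (not isolated), via boronate complex 15 (not isolated)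
Conditions: 13 (1.3 equiv), sBuLi, (−)-sparteine, Et2O, −78 °C, 5 h; 11, −78 °C, 1 h; then 35 °C, 12 h; H2O
Reagents that add atoms: none
Why: In this lithiation–borylation, (−)-sparteine/sBuLi removes the pro-S hydrogen to give the configurationally stable (S)-lithio ester, boron is captured with retention, and the benzyl group then undergoes an antiperiplanar 1,2-metallate shift from boron to carbon with inversion and loss of the benzoate, which sets the (R)-configured carbon of the future lavandulyl chain.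

**Step 8**
Reactants: 16 secondary pinacol boronate; 17 2-bromopropene
Product: 21 2-{3,5-bis(methoxymethoxy)-2-[(2R)-5-methyl-2-(prop-1-en-2-yl)hex-4-en-1-yl]-4-(3-methylbut-2-en-1-yl)phenoxy}oxane, via isopropenyllithium 18 (not isolated), via alkenylboronate complex 19 (not isolated), via iodoboronate 20 (not isolated)
Conditions: 17, tBuLi (2 equiv per 17), THF, −78 °C; 16, −78 °C; I2, THF, −78 °C; NaOMe, MeOH, −78 °C → rt
Reagents that add atoms: iodine, II (held only in intermediate 20)
Why: In this Zweifel olefination, iodonium formation on the alkenyl ate complex triggers a 1,2-shift of the secondary alkyl group from boron to carbon with retention, and methoxide-induced anti-elimination of boron and iodide leaves the isopropenyl group, completing the (R)-lavandulyl chain.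

**Step 9**
Reactants: 2 1,3-bis(methoxymethoxy)benzene
Product: 22 1-iodo-2,4-bis(methoxymethoxy)benzene
Conditions: NIS (1.0 equiv), MeCN, 0 °C → rt
Reagents that add atoms: N-iodosuccinimide, O=C1CCC(=O)N1I
Why: Electrophilic aromatic iodination occurs para to one OMOM and ortho to the other (C4), which is less hindered than the position between them.

**Step 10**
Reactants: 22 1-iodo-2,4-bis(methoxymethoxy)benzene; 23 N-methoxy-N-methylprop-2-enamide
Product: 24 (2E)-3-[2,4-bis(methoxymethoxy)phenyl]-N-methoxy-N-methylprop-2-enamide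
Conditions: Pd(OAc)2 (5 mol %), P(o-tol)3 (10 mol %), Et3N, DMF, 90 °C
Reagents that add atoms: none
Why: Mizoroki–Heck arylation of the acrylamide gives the E-cinnamoyl Weinreb amide by syn-insertion and syn-β-hydride elimination.

**Step 11**
Reactants: 21 lavandulyl arene; 24 ring B Weinreb amide
Product: 28 (2E)-3-[2,4-bis(methoxymethoxy)phenyl]-1-{2-hydroxy-4,6-bis(methoxymethoxy)-3-[(2R)-5-methyl-2-(prop-1-en-2-yl)hex-4-en-1-yl]-5-(3-methylbut-2-en-1-yl)phenyl}prop-2-en-1-one, via aryllithium 25 (not isolated), via lithium hemiaminal 26 (not isolated), via THP chalcone 27 (not isolated)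
Conditions: nBuLi, TMEDA, THF, 0 °C; 24, −78 → 0 °C; H2O; crude in MeOH, PPTS (10 mol %), rt
Reagents that add atoms: none
Why: Directed ortho-metalation at the last ring C–H (between OTHP and OMOM) and 1,2-addition to the Weinreb amide give a chelated hemiaminal that collapses to the E-enone only on quench, and PPTS/MeOH transacetalisation then removes only the THP group, freeing the phenol next to the lavandulyl chain.

**Step 12**
Reactants: 28 2′-hydroxychalcone
Product: 29 (2S)-2-[2,4-bis(methoxymethoxy)phenyl]-5,7-bis(methoxymethoxy)-8-[(2R)-5-methyl-2-(prop-1-en-2-yl)hex-4-en-1-yl]-6-(3-methylbut-2-en-1-yl)-2,3-dihydro-4H-chromen-4-one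
Conditions: BIMP catalyst [thiourea ArNHC(S)NH–CH(tBu)CH2–N=P(4-MeOC6H4)3, Ar = 3,5-(CF3)2C6H3, from tert-leucine] (10 mol %, enantiomer giving 2S), methyl salicylate (20 mol %), toluene, −30 °C; AcOH quench
Reagents that add atoms: none
Why: Proposed new method: an enantioselective 6-endo-trig oxa-Michael cyclisation of a non-activated 2′-hydroxy-6′-alkoxychalcone by a bifunctional iminophosphorane–thiourea superbase under proton-buffered conditions, in which the iminophosphorane (much more basic than the tertiary amine of cinchona catalysts) breaks the O–H···O=C hydrogen bond and ionises the phenol to a tight chiral phosphonium phenoxide ion pair, the thiourea binds the enone carbonyl and the developing enolate so that O1 adds to one face of the β-carbon (2S, catalyst-controlled, with the catalyst enantiomer chosen by the sense that a lavandulyl-free model chalcone shows), the 6′-OMOM group twists the aryl ketone so that closure is downhill, the MOM ether on O5 leaves O1 as the only possible nucleophile so that only the 8-lavandulyl-6-prenyl isomer can form, and methyl salicylate (acidity close to that of 28, far above that of C3–H in 29) keeps the base protonated at high conversion so that the retro-oxa-Michael path that would erode the 2S:2R ratio stays closed; the closest known reactions are the quinine–thiourea-catalysed cyclisation of α-alkoxycarbonyl-activated 2′-hydroxychalcones to flavanones and iminophosphorane-catalysed intramolecular oxa-Michael additions of alcohols to unsaturated esters.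

**Step 13**
Reactants: 29 tetra-MOM flavanone
Product: 30 Kushenol B
Conditions: 3 M aq HCl, MeOH, 40 °C
Reagents that add atoms: none
Why: Acid-catalysed methanolysis of the four MOM acetals frees the phenols, while C2 has no low-energy acid-mediated epimerisation path and the isolated alkenes tolerate brief mild acid.

**Compound list**
1 | resorcinol | Oc1cccc(O)c1 | starting material
2 | 1,3-bis(methoxymethoxy)benzene | COCOc1cccc(OCOC)c1 | intermediate
3 | prenyl bromide (1-bromo-3-methylbut-2-ene) | CC(C)=CCBr | starting material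
4 | [2,6-bis(methoxymethoxy)phenyl]lithium | [Li]c1c(OCOC)cccc1OCOC | intermediate
5 | 1,3-bis(methoxymethoxy)-2-(3-methylbut-2-en-1-yl)benzene | COCOc1cccc(OCOC)c1CC=C(C)C | intermediate
6 | 2-[3,5-bis(methoxymethoxy)-4-(3-methylbut-2-en-1-yl)phenyl]-4,4,5,5-tetramethyl-1,3,2-dioxaborolane | COCOc1cc(B2OC(C)(C)C(C)(C)O2)cc(OCOC)c1CC=C(C)C | intermediate
7 | 3,5-bis(methoxymethoxy)-4-(3-methylbut-2-en-1-yl)phenol | COCOc1cc(O)cc(OCOC)c1CC=C(C)C | intermediate
8 | 2-[3,5-bis(methoxymethoxy)-4-(3-methylbut-2-en-1-yl)phenoxy]oxane (acetal carbon unspecified) | COCOc1cc(OC2CCCCO2)cc(OCOC)c1CC=C(C)C | intermediate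
9 | [2,4-bis(methoxymethoxy)-3-(3-methylbut-2-en-1-yl)-6-(oxan-2-yloxy)phenyl]lithium | [Li]c1c(OC2CCCCO2)cc(OCOC)c(CC=C(C)C)c1OCOC | intermediate
10 | lithium aryl(bromomethyl)pinacolborate from 9 | [Li+].BrC[B-]1(c2c(OC3CCCCO3)cc(OCOC)c(CC=C(C)C)c2OCOC)OC(C)(C)C(C)(C)O1 | intermediate
11 | 2-{[2,4-bis(methoxymethoxy)-3-(3-methylbut-2-en-1-yl)-6-(oxan-2-yloxy)phenyl]methyl}-4,4,5,5-tetramethyl-1,3,2-dioxaborolane | CC1(C)OB(Cc2c(OC3CCCCO3)cc(OCOC)c(CC=C(C)C)c2OCOC)OC1(C)C | intermediate
12 | 4-methylpent-3-en-1-ol | CC(C)=CCCO | starting material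
13 | 4-methylpent-3-en-1-yl 2,4,6-triisopropylbenzoate | CC(C)=CCCOC(=O)c1c(C(C)C)cc(C(C)C)cc1C(C)C | intermediate
14 | (1S)-1-lithio-4-methylpent-3-en-1-yl 2,4,6-triisopropylbenzoate, (−)-sparteine complex (drawn without the diamine) | CC(C)=CC[C@H]([Li])OC(=O)c1c(C(C)C)cc(C(C)C)cc1C(C)C | intermediate
15 | lithium boronate complex of 14 and 11 (carbinol carbon S) | [Li+].CC(C)=CC[C@H]([B-]1(Cc2c(OC3CCCCO3)cc(OCOC)c(CC=C(C)C)c2OCOC)OC(C)(C)C(C)(C)O1)OC(=O)c1c(C(C)C)cc(C(C)C)cc1C(C)C | intermediate
16 | 2-{(2R)-1-[2,4-bis(methoxymethoxy)-3-(3-methylbut-2-en-1-yl)-6-(oxan-2-yloxy)phenyl]-5-methylhex-4-en-2-yl}-4,4,5,5-tetramethyl-1,3,2-dioxaborolane | CC(C)=CC[C@H](Cc1c(OC2CCCCO2)cc(OCOC)c(CC=C(C)C)c1OCOC)B1OC(C)(C)C(C)(C)O1 | intermediate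
17 | 2-bromopropene | C=C(C)Br | starting material
18 | prop-1-en-2-yllithium | [Li]C(C)=C | intermediate
19 | lithium isopropenyl ate complex of 16 (alkyl carbon R) | [Li+].CC(C)=CC[C@H](Cc1c(OC2CCCCO2)cc(OCOC)c(CC=C(C)C)c1OCOC)[B-]1(C(C)=C)OC(C)(C)C(C)(C)O1 | intermediate
20 | β-iodo tertiary boronate after the 1,2-shift (lavandulyl carbon R; quaternary carbon as a mixture) | CC(C)=CC[C@H](Cc1c(OC2CCCCO2)cc(OCOC)c(CC=C(C)C)c1OCOC)C(C)(CI)B1OC(C)(C)C(C)(C)O1 | intermediate
21 | 2-{3,5-bis(methoxymethoxy)-2-[(2R)-5-methyl-2-(prop-1-en-2-yl)hex-4-en-1-yl]-4-(3-methylbut-2-en-1-yl)phenoxy}oxane | C=C(C)[C@H](CC=C(C)C)Cc1c(OC2CCCCO2)cc(OCOC)c(CC=C(C)C)c1OCOC | intermediate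
22 | 1-iodo-2,4-bis(methoxymethoxy)benzene | COCOc1ccc(I)c(OCOC)c1 | intermediate
23 | N-methoxy-N-methylprop-2-enamide | C=CC(=O)N(C)OC | starting material
24 | (2E)-3-[2,4-bis(methoxymethoxy)phenyl]-N-methoxy-N-methylprop-2-enamide | COCOc1ccc(/C=C/C(=O)N(C)OC)c(OCOC)c1 | intermediate
25 | aryllithium from 21 (lithium between OTHP and OMOM) | C=C(C)[C@H](CC=C(C)C)Cc1c(OC2CCCCO2)c([Li])c(OCOC)c(CC=C(C)C)c1OCOC | intermediate
26 | lithium N-methoxy-N-methyl hemiaminal alkoxide from 25 and 24 | C=C(C)[C@H](CC=C(C)C)Cc1c(OC2CCCCO2)c(C(O[Li])(N(C)OC)/C=C/c2ccc(OCOC)cc2OCOC)c(OCOC)c(CC=C(C)C)c1OCOC | intermediate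
27 | 2′-O-THP chalcone | C=C(C)[C@H](CC=C(C)C)Cc1c(OC2CCCCO2)c(C(=O)/C=C/c2ccc(OCOC)cc2OCOC)c(OCOC)c(CC=C(C)C)c1OCOC | intermediate
28 | (2E)-3-[2,4-bis(methoxymethoxy)phenyl]-1-{2-hydroxy-4,6-bis(methoxymethoxy)-3-[(2R)-5-methyl-2-(prop-1-en-2-yl)hex-4-en-1-yl]-5-(3-methylbut-2-en-1-yl)phenyl}prop-2-en-1-one | C=C(C)[C@H](CC=C(C)C)Cc1c(O)c(C(=O)/C=C/c2ccc(OCOC)cc2OCOC)c(OCOC)c(CC=C(C)C)c1OCOC | intermediate
29 | (2S)-2-[2,4-bis(methoxymethoxy)phenyl]-5,7-bis(methoxymethoxy)-8-[(2R)-5-methyl-2-(prop-1-en-2-yl)hex-4-en-1-yl]-6-(3-methylbut-2-en-1-yl)-2,3-dihydro-4H-chromen-4-one | C=C(C)[C@H](CC=C(C)C)Cc1c(OCOC)c(CC=C(C)C)c(OCOC)c2c1O[C@H](c1ccc(OCOC)cc1OCOC)CC2=O | intermediate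
30 | Kushenol B, (2S)-2-(2,4-dihydroxyphenyl)-5,7-dihydroxy-8-[(2R)-5-methyl-2-(prop-1-en-2-yl)hex-4-en-1-yl]-6-(3-methylbut-2-en-1-yl)-2,3-dihydro-4H-chromen-4-one | C=C(C)[C@H](CC=C(C)C)Cc1c(O)c(CC=C(C)C)c(O)c2c1O[C@H](c1ccc(O)cc1O)CC2=O | target

**Step count**
Total: 13 steps. Longest linear sequence: 10 steps (1, 2, 3, 4, 5, 7, 8, 11, 12, 13).

**Steps most likely to fail, with fallbacks**

Step 12 (the proposed new cyclisation; risks are low rate on the hydrogen-bonded phenol or a poor 2S:2R ratio). The fallback sets out from 28 and comes back at 29. Compound 28 is cyclised under thermodynamic control (NaOAc, EtOH, reflux), the standard closure of 2′-hydroxy-6′-alkoxychalcones. This gives 29 together with its C2 epimer, the (2R)-flavanone F1. Because the lavandulyl centre is fixed, 29 and F1 are diastereomers and are separated by preparative HPLC. F1 is returned to the same conditions, where ring opening and reclosure re-equilibrate it, and is recycled.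

Step 7 (the hindered, acetal-rich benzylic boronate 11 may capture the lithiated ester slowly or reversibly, giving low yield or eroded selectivity). The fallback sets out from 13 and from 8 and comes back at 21, so that the chain is made off the ring by the same kind of boronate shifts and attached by cross-coupling. Ester 13 is lithiated with sBuLi/(+)-sparteine to the (R)-lithio ester F2. F2 is trapped with isopropenylboronic acid pinacol ester and warmed, which gives the (S)-allylic boronate 2-[(3S)-2,6-dimethylhepta-1,5-dien-3-yl]-4,4,5,5-tetramethyl-1,3,2-dioxaborolane F3. In the same flask, Matteson homologation (BrCH2Cl, nBuLi, −78 °C → rt) gives (S)-lavandulyl pinacol boronate F4. Separately, aryllithium 9 (from 8, as in step 5) is quenched with 1,2-dibromotetrachloroethane to the aryl bromide F5. A B-alkyl Suzuki–Miyaura coupling of F4 with F5 (Pd(OAc)2, SPhos, K3PO4, toluene/H2O, 90 °C) gives 21. The opposite sparteine enantiomer is needed here because the migrating group is now isopropenyl.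

Step 3 (the prenyl alkene may be hydroborated or isomerised under the iridium conditions). The fallback sets out from 2 and comes back at 7, introducing the oxygen before the alkene. Compound 2 is borylated under the same iridium conditions to the boronate F6 and oxidised in the same flask (H2O2, NaOH) to 3,5-bis(methoxymethoxy)phenol F7. F7 is silylated (TIPSCl, imidazole, DMF) to the triisopropylsilyl ether F8. nBuLi then lithiates only between the two OMOM groups, since the bulky silyl ether shields its own flanks, giving aryllithium F9. Prenylation with 3 (CuI catalysis) gives the prenylated silyl ether F10, and TBAF in THF gives 7.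

**Further compounds**
F1 | step 12 | (2R)-2-[2,4-bis(methoxymethoxy)phenyl]-5,7-bis(methoxymethoxy)-8-[(2R)-5-methyl-2-(prop-1-en-2-yl)hex-4-en-1-yl]-6-(3-methylbut-2-en-1-yl)-2,3-dihydro-4H-chromen-4-one | C=C(C)[C@H](CC=C(C)C)Cc1c(OCOC)c(CC=C(C)C)c(OCOC)c2c1O[C@@H](c1ccc(OCOC)cc1OCOC)CC2=O
F2 | step 7 | (1R)-1-lithio-4-methylpent-3-en-1-yl 2,4,6-triisopropylbenzoate, (+)-sparteine complex (drawn without the diamine) | CC(C)=CC[C@@H]([Li])OC(=O)c1c(C(C)C)cc(C(C)C)cc1C(C)C
F3 | step 7 | 2-[(3S)-2,6-dimethylhepta-1,5-dien-3-yl]-4,4,5,5-tetramethyl-1,3,2-dioxaborolane | C=C(C)[C@H](CC=C(C)C)B1OC(C)(C)C(C)(C)O1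
F4 | step 7 | 2-[(2S)-5-methyl-2-(prop-1-en-2-yl)hex-4-en-1-yl]-4,4,5,5-tetramethyl-1,3,2-dioxaborolane | C=C(C)[C@H](CC=C(C)C)CB1OC(C)(C)C(C)(C)O1
F5 | step 7 | 2-[2-bromo-3,5-bis(methoxymethoxy)-4-(3-methylbut-2-en-1-yl)phenoxy]oxane | Brc1c(OC2CCCCO2)cc(OCOC)c(CC=C(C)C)c1OCOC
F6 | step 3 | 2-[3,5-bis(methoxymethoxy)phenyl]-4,4,5,5-tetramethyl-1,3,2-dioxaborolane | COCOc1cc(B2OC(C)(C)C(C)(C)O2)cc(OCOC)c1
F7 | step 3 | 3,5-bis(methoxymethoxy)phenol | COCOc1cc(O)cc(OCOC)c1
F8 | step 3 | [3,5-bis(methoxymethoxy)phenoxy]tri(propan-2-yl)silane | COCOc1cc(O[Si](C(C)C)(C(C)C)C(C)C)cc(OCOC)c1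
F9 | step 3 | {2,6-bis(methoxymethoxy)-4-[tri(propan-2-yl)silyloxy]phenyl}lithium | [Li]c1c(OCOC)cc(O[Si](C(C)C)(C(C)C)C(C)C)cc1OCOC
F10 | step 3 | [3,5-bis(methoxymethoxy)-4-(3-methylbut-2-en-1-yl)phenoxy]tri(propan-2-yl)silane | COCOc1cc(O[Si](C(C)C)(C(C)C)C(C)C)cc(OCOC)c1CC=C(C)C
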